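All runs are calculated with constants of no real substance; scatter was added.

**What stood.** The constants of the steps were hidden from me, so I reckoned from two earlier runs, in which G dissolves and J takes up X to give J.X, all in percent of the G charged.

| flask | G | X | remark | time |
|---|---|---|---|---|
| Saturday's | 0.20 M | 0.21 M | run made earlier |  |
| Tuesday's | 0.20 M | 0.73 M | run made earlier |  |
| amber | 0.20 M | 0.160 M |  | 4.0 d |
| ochre | 0.20 M | 0.240 M |  | 4.0 d |
| violet | 0.20 M | 0.500 M |  | 4.0 d |

- Saturday's (time / d: J.X / %): 0.208: 1.4; 0.417: 0; 0.833: 0.7; 1.67: 3.0; 3.00: 5.7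
- Tuesday's (time / d: J.X / %): 0.208: 2.1; 0.417: 0.9; 0.833: 5.8; 1.67: 9.9; 3.00: 16.8

(standard deviation of a reading: 1 percentage point)

- given per volume of solution although it is solid: G
- the analysis behind the earlier runs scatters by 1 percentage point, standard deviation
- candidate steps: J + X -> J.X; X + J.X -> X.J.X; X + X.J.X -> X.X.J.X; X <-> Z; G <-> J
- at the start none of G is in solution

- amount of J.X at the end, in percent of the G charged, for each flask in turn (amber, ochre, violet)

**An odd pair.** Tuesday's run charged 3.48 times the X of Saturday's, yet at 3.00 d its J.X stood at 2.95 times Saturday's, a smaller ratio than the charges'. But a scatter of 1 percentage point matters on Saturday's 5.7%: one deviation lower, the ratio is 3.57, more than the charge ratio, so the two numbers do not conflict.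

**My reckoning.** I compared the two runs at one time, on the assumption that they share one time course, so that time drops out of their ratio. The logarithm of the J.X ratio over the logarithm of the charge ratio is the apparent order in X, here 0.868, a reading with that scatter, taken at that one time. Saturday's reading stretched in proportion to time gives 7.60% at 4.0 d. Scaled by the order, this gave me 6.00% for amber, 8.53% for ochre and 16.1% for violet.

**The forecast.** It said 5.9%, 8.5% and 15.5%, slightly different from mine, on the view that “J stays roughly constant, held by the dissolving solid”.

**The result.** The flasks gave 5.88%, 8.55% and 16.2%, so the apparent order at 4.0 d was 0.923 from amber to ochre and 0.871 from ochre to violet.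

    J + X → J.X (k = 0.0436 M⁻¹ h⁻¹)
    X + J.X → X.J.X (k = 0.00916 M⁻¹ h⁻¹)
    X + X.J.X → X.X.J.X (k = 0.0591 M⁻¹ h⁻¹)
    X ⇌ Z (K = 1.50, k = 0.0518 h⁻¹)
    G ⇌ J, rate k5*(cs5 - [J]) while solid is left; crystals form when [J] > cs5 (solubility = 0.0540 M, k = 0.0627 h⁻¹)

In amber, X to Z had 60% of its turnover up to the end behind it after 0.400 d, and the dissolving of G had 38%. From 2.00 d to 4.00 d, amber's J went from 24.7% to 25.9% and its X from 38.9% to 36.3% of its own charge, while J.X climbed from 2.80% to 5.88%.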